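**Plan** (ring numbered as a 2,5-dihydroxy-3-methyl-6-alkyl-1,4-benzoquinone: C1 and C4 carbonyls, C6 bears the chain C1′–C19′)
- Retrosynthesis: the two O–H groups are masked as O–Et (23). The ring is then cut at C1–C6, the bond between the chain-bearing carbon and its oxygen-bearing neighbour (C1 is C=O or C–OH in the two identical tautomers). This leads back through a dienylketene to the four-membered ring of cyclobutenone 19.
- Enabling feature: the six-membered ring is fully substituted. C1(O)–C2(O)–C3(CH3)–C4(O) has the pattern of squaric acid with one oxygen replaced by methyl, and C5(O)=C6(chain) is an enol ether. A C4 squarate plus a C2 ynol ether therefore supply all six ring atoms with every substituent in place.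
- Further cuts: C3–CH3 (MeLi with 1,3-carbonyl transposition), C4–C5 (α-lithio enol ether + diethyl squarate), C6–C1′ (ethoxyacetylide + iodide), C1′–C2′ (Grignard + CH2O), C13′–C14′ (hexynyllithium + 1,12-dibromododecane).
- Forward order: the chain is joined first (steps 1–4), then the two-carbon enol ether unit (steps 5–6) and the squarate (steps 7–8). The only carbocycle of the target arises in step 9 by ring expansion of the four-membered ring; steps 10–11 set the quinone oxidation level and free the hydroxyls.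
- Stereochemistry: the target has no stereocentre. Its (E)-double bond comes from dissolving-metal reduction of an internal alkyne (step 3) and is not touched again. The cyclobutenone stereocentre is racemic and vanishes on aromatisation.

Key step: step 9

Step 1
Reactants: 1 hex-1-yne; 2 1,12-dibromododecane
Product: 4 1-bromooctadec-13-yne, via hex-1-ynyllithium 3 (not isolated)
Conditions: n-BuLi, THF, −78 → 0 °C; then 2 (3 equiv), DMPU, 0 °C → rt
Reagents that add atoms: none
Why: SN2 alkylation of a lithium acetylide with a primary bromide in a dipolar cosolvent, the excess of dibromide suppressing double alkylation.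

Step 2
Reactants: 4 1-bromooctadec-13-yne
Product: 6 nonadec-14-yn-1-ol, via Grignard reagent 5 (not isolated)
Conditions: Mg, THF, reflux; (CH2O)n, 0 °C → rt; aq NH4Cl
Reagents that add atoms: formaldehyde (as paraformaldehyde), C=O
Why: Grignard formation at the primary bromide (the internal alkyne is inert) and addition to formaldehyde should give the one-carbon-homologated primary alcohol.

Step 3
Reactants: 6 nonadec-14-yn-1-ol
Product: 7 (14E)-nonadec-14-en-1-ol
Conditions: Na, NH3(l)/THF, −33 °C; NH4Cl
Reagents that add atoms: none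
Why: dissolving-metal reduction of the internal alkyne passes through the trans vinyl radical/anion, so protonation should deliver the (E)-alkene only, the alkoxide being inert.

Step 4
Reactants: 7 (14E)-nonadec-14-en-1-ol
Product: 8 (14E)-1-iodononadec-14-ene
Conditions: I2, PPh3, imidazole, CH2Cl2, 0 °C → rt
Reagents that add atoms: iodine, II
Why: Appel-type iodination by SN2 displacement of the oxyphosphonium group, which leaves the isolated alkene untouched.

Step 5
Reactants: 9 ethoxyethyne; 8 (14E)-1-iodononadec-14-ene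
Product: 11 (16E)-1-ethoxyhenicos-16-en-1-yne, via lithium ethoxyacetylide 10 (not isolated)
Conditions: 9, n-BuLi, THF, −78 °C; then 8, HMPA, −78 °C → rt
Reagents that add atoms: none
Why: SN2 alkylation of lithium ethoxyacetylide with a primary iodide in THF/HMPA, the standard entry to 1-ethoxy-1-alkynes; it forms the C6–C1′ bond.

Step 6
Reactants: 11 (16E)-1-ethoxyhenicos-16-en-1-yne
Product: 12 tributyl[(1E,16E)-1-ethoxyhenicosa-1,16-dien-1-yl]stannane
Conditions: Bu3SnH, Pd(PPh3)4 (2 mol %), THF, 0 °C → rt
Reagents that add atoms: tributyltin hydride, CCCC[SnH](CCCC)CCCC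
Why: Pd(0)-catalysed hydrostannation of a 1-alkoxy-1-alkyne is a syn addition that places tin on the oxygen-bearing carbon, so the (1E) α-stannyl enol ether is expected and the remote disubstituted alkene should not react.

Step 7
Reactants: 12 tributyl[(1E,16E)-1-ethoxyhenicosa-1,16-dien-1-yl]stannane; 13 diethyl squarate (3,4-diethoxycyclobut-3-ene-1,2-dione)
Product: 16 4-[(tert-butyldimethylsilyl)oxy]-2,3-diethoxy-4-[(1Z,16E)-1-ethoxyhenicosa-1,16-dien-1-yl]cyclobut-2-en-1-one (racemic), via alkenyllithium 14 (not isolated), via lithium alkoxide 15 (not isolated)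
Conditions: n-BuLi, THF, −78 °C; 13, −78 °C; TBSOTf, −78 → 0 °C; aq NaHCO3
Reagents that add atoms: tert-butyldimethylsilyl trifluoromethanesulfonate, CC(C)(C)[Si](C)(C)OS(=O)(=O)C(F)(F)F
Why: tin–lithium exchange with retention gives a configurationally stable α-ethoxyalkenyllithium that adds 1,2 to one squarate carbonyl (forming C4–C5), and the tertiary alkoxide is silylated in situ; the new quaternary centre forms as a racemate and is destroyed in step 9.

Step 8
Reactants: 16 4-[(tert-butyldimethylsilyl)oxy]-2,3-diethoxy-4-[(1Z,16E)-1-ethoxyhenicosa-1,16-dien-1-yl]cyclobut-2-en-1-one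
Product: 19 4-[(tert-butyldimethylsilyl)oxy]-2-ethoxy-4-[(1Z,16E)-1-ethoxyhenicosa-1,16-dien-1-yl]-3-methylcyclobut-2-en-1-one (racemic), via lithium alkoxide 17 (not isolated), via trifluoroacetate 18 (not isolated)
Conditions: MeLi, THF, −78 °C; (CF3CO)2O, −78 °C; aq NaHCO3, −78 °C → rt
Reagents that add atoms: methyllithium, [Li]C; water, O
Why: 1,2-addition of MeLi to the vinylogous-ester carbonyl, O-trifluoroacetylation, ionisation to the ethoxy-stabilised cyclobutenyl cation and hydrolysis at the former β-carbon (a Stork–Danheiser-type 1,3-carbonyl transposition known for squarate adducts) should put methyl on C3 and keep ethoxy on C2, while the silyl ether cannot ionise and the cold buffered work-up spares the enol ether.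

Step 9
Reactants: 19 4-[(tert-butyldimethylsilyl)oxy]-2-ethoxy-4-[(1Z,16E)-1-ethoxyhenicosa-1,16-dien-1-yl]-3-methylcyclobut-2-en-1-one
Product: 22 4-[(tert-butyldimethylsilyl)oxy]-2,5-diethoxy-3-methyl-6-[(14E)-nonadec-14-en-1-yl]phenol, via dienylketene 20 (not isolated), via cyclohexa-2,4-dienone 21 (not isolated)
Conditions: degassed toluene, 110 °C
Reagents that add atoms: none
Why: Heating opens the cyclobutenone by a conrotatory 4π electrocyclic reaction in which the silyloxy donor on C4 rotates outward, so the 1-ethoxyalkenyl group ends cis to the ketene in 20. The ketene carbon then bonds to the alkene CH that carries the chain in a thermal disrotatory 6π electrocyclisation, which closes the six-membered carbocycle by joining the two termini of the C=C=O/C=C/C=C triene and gives dienone 21; enolisation gives phenol 22. The closest known reaction type is the thermal ring expansion of squarate-derived 4-alkenyl-4-oxycyclobutenones to hydroquinones (Moore/Liebeskind). The only new stereocentre, the sp3 CH of 21, forms as a racemate and is erased on aromatisation, and the remote (E)-alkene takes no part. The selectivity needed is regiochemical and is built into 19: the chain carbon can bond only to the ketene carbon, so methyl ends para to the chain with oxygen on the four other ring carbons; the inward rotation of the alkenyl group is secured by the stronger donor (OSi) on the same carbon, and the (Z)-enol ether from steps 6–7 turns H rather than the chain into the closing termini.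

Step 10
Reactants: 22 4-[(tert-butyldimethylsilyl)oxy]-2,5-diethoxy-3-methyl-6-[(14E)-nonadec-14-en-1-yl]phenol
Product: 23 2,5-diethoxy-3-methyl-6-[(14E)-nonadec-14-en-1-yl]cyclohexa-2,5-diene-1,4-dione
Conditions: (NH4)2Ce(NO3)6, MeCN/H2O, 0 °C
Reagents that add atoms: none
Why: two-electron oxidation of a p-silyloxyphenol by Ce(IV) with loss of the silyl group as silanol should give the p-quinone, the para OH/OSi pair directing oxidation away from the ethoxy-bearing carbons; an isolated alkene tolerates brief exposure at 0 °C.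

Step 11
Reactants: 23 2,5-diethoxy-3-methyl-6-[(14E)-nonadec-14-en-1-yl]cyclohexa-2,5-diene-1,4-dione
Product: 24 2,5-dihydroxy-3-methyl-6-[(14E)-nonadec-14-en-1-yl]cyclohexa-2,5-diene-1,4-dione (target)
Conditions: 2 M aq NaOH, EtOH/THF, rt → 50 °C (Ar); then 1 M HCl
Reagents that add atoms: sodium hydroxide, [Na+].[OH-]
Why: each ethoxy group is a vinylogous ester, so hydroxide should add at the ethoxy-bearing ring carbon and expel ethoxide (addition–elimination); the resulting bis-enolate resists further attack and acidification gives the dihydroxyquinone.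

**Compound list**
1 | hex-1-yne | CCCCC#C | starting material
2 | 1,12-dibromododecane | BrCCCCCCCCCCCCBr | starting material
3 | hex-1-ynyllithium | CCCCC#C[Li] | intermediate (not isolated)
4 | 1-bromooctadec-13-yne | CCCCC#CCCCCCCCCCCCCBr | intermediate
5 | octadec-13-yn-1-ylmagnesium bromide | CCCCC#CCCCCCCCCCCCC[Mg]Br | intermediate (not isolated)
6 | nonadec-14-yn-1-ol | CCCCC#CCCCCCCCCCCCCCO | intermediate
7 | (14E)-nonadec-14-en-1-ol | CCCC/C=C/CCCCCCCCCCCCCO | intermediate
8 | (14E)-1-iodononadec-14-ene | CCCC/C=C/CCCCCCCCCCCCCI | intermediate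
9 | ethoxyethyne | CCOC#C | starting material
10 | lithium ethoxyacetylide | CCOC#C[Li] | intermediate (not isolated)
11 | (16E)-1-ethoxyhenicos-16-en-1-yne | CCCC/C=C/CCCCCCCCCCCCCC#COCC | intermediate
12 | tributyl[(1E,16E)-1-ethoxyhenicosa-1,16-dien-1-yl]stannane | CCCC/C=C/CCCCCCCCCCCCC/C=C(\OCC)[Sn](CCCC)(CCCC)CCCC | intermediate
13 | diethyl squarate (3,4-diethoxycyclobut-3-ene-1,2-dione) | CCOC1=C(OCC)C(=O)C1=O | starting material
14 | [(1Z,16E)-1-ethoxyhenicosa-1,16-dien-1-yl]lithium | CCCC/C=C/CCCCCCCCCCCCC/C=C(\OCC)[Li] | intermediate (not isolated)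
15 | lithium 2,3-diethoxy-1-[(1Z,16E)-1-ethoxyhenicosa-1,16-dien-1-yl]-4-oxocyclobut-2-en-1-olate (racemic) | CCCC/C=C/CCCCCCCCCCCCC/C=C(\OCC)C1(O[Li])C(OCC)=C(OCC)C1=O | intermediate (not isolated)
16 | 4-[(tert-butyldimethylsilyl)oxy]-2,3-diethoxy-4-[(1Z,16E)-1-ethoxyhenicosa-1,16-dien-1-yl]cyclobut-2-en-1-one (racemic) | CCCC/C=C/CCCCCCCCCCCCC/C=C(\OCC)C1(O[Si](C)(C)C(C)(C)C)C(OCC)=C(OCC)C1=O | intermediate
17 | lithium 4-[(tert-butyldimethylsilyl)oxy]-2,3-diethoxy-4-[(1Z,16E)-1-ethoxyhenicosa-1,16-dien-1-yl]-1-methylcyclobut-2-en-1-olate (diastereomer mixture) | CCCC/C=C/CCCCCCCCCCCCC/C=C(\OCC)C1(O[Si](C)(C)C(C)(C)C)C(OCC)=C(OCC)C1(C)O[Li] | intermediate (not isolated)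
18 | 4-[(tert-butyldimethylsilyl)oxy]-2,3-diethoxy-4-[(1Z,16E)-1-ethoxyhenicosa-1,16-dien-1-yl]-1-methylcyclobut-2-en-1-yl trifluoroacetate (diastereomer mixture) | CCCC/C=C/CCCCCCCCCCCCC/C=C(\OCC)C1(O[Si](C)(C)C(C)(C)C)C(OCC)=C(OCC)C1(C)OC(=O)C(F)(F)F | intermediate (not isolated)
19 | 4-[(tert-butyldimethylsilyl)oxy]-2-ethoxy-4-[(1Z,16E)-1-ethoxyhenicosa-1,16-dien-1-yl]-3-methylcyclobut-2-en-1-one (racemic) | CCCC/C=C/CCCCCCCCCCCCC/C=C(\OCC)C1(O[Si](C)(C)C(C)(C)C)C(C)=C(OCC)C1=O | intermediate
20 | (3E,5Z,20E)-4-[(tert-butyldimethylsilyl)oxy]-2,5-diethoxy-3-methylpentacosa-1,3,5,20-tetraen-1-one (dienylketene) | CCCC/C=C/CCCCCCCCCCCCC/C=C(\OCC)/C(O[Si](C)(C)C(C)(C)C)=C(C)\C(OCC)=C=O | intermediate (not isolated)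
21 | 4-[(tert-butyldimethylsilyl)oxy]-2,5-diethoxy-3-methyl-6-[(14E)-nonadec-14-en-1-yl]cyclohexa-2,4-dien-1-one (racemic) | CCCC/C=C/CCCCCCCCCCCCCC1C(=O)C(OCC)=C(C)C(O[Si](C)(C)C(C)(C)C)=C1OCC | intermediate (not isolated)
22 | 4-[(tert-butyldimethylsilyl)oxy]-2,5-diethoxy-3-methyl-6-[(14E)-nonadec-14-en-1-yl]phenol | CCCC/C=C/CCCCCCCCCCCCCc1c(O)c(OCC)c(C)c(O[Si](C)(C)C(C)(C)C)c1OCC | intermediate
23 | 2,5-diethoxy-3-methyl-6-[(14E)-nonadec-14-en-1-yl]cyclohexa-2,5-diene-1,4-dione | CCCC/C=C/CCCCCCCCCCCCCC1=C(OCC)C(=O)C(C)=C(OCC)C1=O | intermediate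
24 | 2,5-dihydroxy-3-methyl-6-[(14E)-nonadec-14-en-1-yl]cyclohexa-2,5-diene-1,4-dione | CCCC/C=C/CCCCCCCCCCCCCC1=C(O)C(=O)C(C)=C(O)C1=O | target

Total step count: 11. Longest linear sequence: 11 steps (1 → 24; 2, 9 and 13 are purchased).

**Steps most likely to fail**

Step 8. The enol ether may be lost during the ionisation, either by C-trifluoroacetylation at its β-carbon or by acid hydrolysis. The silyl group may also migrate to the neighbouring new alkoxide, which would move the ionisation to the wrong carbon. Fallback: the two ring carbons are carried as an acid-stable alkyne and the C5 oxygen is introduced after ring formation; it sets out from 8 and comes back at 24. Iodide 8 and lithium acetylide–ethylenediamine complex (DMSO, rt) should give (16E)-henicos-16-en-1-yne F1. Treatment of F1 with n-BuLi (THF, −78 °C), then 13, then TBSOTf, should give 4-[(tert-butyldimethylsilyl)oxy]-2,3-diethoxy-4-[(16E)-henicos-16-en-1-yn-1-yl]cyclobut-2-en-1-one F2. MeLi followed by trifluoroacetic anhydride, as in step 8 but now without an acid-labile group, should give 4-[(tert-butyldimethylsilyl)oxy]-2-ethoxy-4-[(16E)-henicos-16-en-1-yn-1-yl]-3-methylcyclobut-2-en-1-one F3. TBAF/AcOH should free the tertiary alcohol 2-ethoxy-4-[(16E)-henicos-16-en-1-yn-1-yl]-4-hydroxy-3-methylcyclobut-2-en-1-one F4. Heating F4 in toluene (Moore cyclisation: ring opening, closure of the same ring bond between the ketene carbon and the chain-bearing alkyne carbon to a diradical, hydrogen transfer from O to C5) should give 3-ethoxy-2-methyl-5-[(14E)-nonadec-14-en-1-yl]cyclohexa-2,5-diene-1,4-dione F5. Nucleophilic epoxidation of its only non-oxygenated ring double bond (H2O2, Na2CO3, aq THF, 0 °C) should give 3-ethoxy-4-methyl-1-[(14E)-nonadec-14-en-1-yl]-7-oxabicyclo[4.1.0]hept-3-ene-2,5-dione F6. Aqueous NaOH (base-induced opening of the epoxyquinone to the hydroxyquinone and hydrolysis of the ethoxy group), then HCl, should give 24.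

Step 5. The SN2 displacement on the long-chain iodide may be slow and lose out to E2 elimination, and the ynol ether may be hydrated or polymerise on work-up. Fallback: the triple bond is made by elimination instead of alkylation; it sets out from 8 and comes back at 11. Iodide 8 is treated with Mg (THF) and then 2-ethoxy-N-methoxy-N-methylacetamide to give (16E)-1-ethoxyhenicos-16-en-2-one F7. Enolisation toward the ethoxy-bearing carbon (LiHMDS, THF/DMPU, −78 °C; chelation by the ethoxy oxygen is expected to direct it) and trapping with PhNTf2 should give (1Z,16E)-1-ethoxyhenicosa-1,16-dien-2-yl trifluoromethanesulfonate F8. Anti-elimination of triflate with KOt-Bu (THF, −78 °C) should give 11.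

Step 9. The dienylketene may be diverted before it cyclises (dimerisation, capture by adventitious water), or closure at the fully substituted termini may be slow enough for the material to decompose. Fallback: the ring is taken from an arene and the chain is joined to it, with no ring closure; it sets out from 8 and comes back at 24. Commercial 1,2,4,5-tetramethoxybenzene is lithiated (n-BuLi, TMEDA, THF) and methylated (MeI) to 1,2,4,5-tetramethoxy-3-methylbenzene F9. A second directed lithiation at the remaining ring C–H and alkylation with 8 (THF/HMPA) should give 1,2,4,5-tetramethoxy-3-methyl-6-[(14E)-nonadec-14-en-1-yl]benzene F10. Ceric ammonium nitrate (MeCN/H2O, 0 °C) should give 2,5-dimethoxy-3-methyl-6-[(14E)-nonadec-14-en-1-yl]cyclohexa-2,5-diene-1,4-dione F11. Hydrolysis as in step 11 (aq NaOH, then HCl) should give 24.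

**Further compounds**
F1 | step 8 | (16E)-henicos-16-en-1-yne | CCCC/C=C/CCCCCCCCCCCCCC#C
F2 | step 8 | 4-[(tert-butyldimethylsilyl)oxy]-2,3-diethoxy-4-[(16E)-henicos-16-en-1-yn-1-yl]cyclobut-2-en-1-one | CCCC/C=C/CCCCCCCCCCCCCC#CC1(O[Si](C)(C)C(C)(C)C)C(OCC)=C(OCC)C1=O
F3 | step 8 | 4-[(tert-butyldimethylsilyl)oxy]-2-ethoxy-4-[(16E)-henicos-16-en-1-yn-1-yl]-3-methylcyclobut-2-en-1-one | CCCC/C=C/CCCCCCCCCCCCCC#CC1(O[Si](C)(C)C(C)(C)C)C(C)=C(OCC)C1=O
F4 | step 8 | 2-ethoxy-4-[(16E)-henicos-16-en-1-yn-1-yl]-4-hydroxy-3-methylcyclobut-2-en-1-one | CCCC/C=C/CCCCCCCCCCCCCC#CC1(O)C(C)=C(OCC)C1=O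
F5 | step 8 | 3-ethoxy-2-methyl-5-[(14E)-nonadec-14-en-1-yl]cyclohexa-2,5-diene-1,4-dione | CCCC/C=C/CCCCCCCCCCCCCC1=CC(=O)C(C)=C(OCC)C1=O
F6 | step 8 | 3-ethoxy-4-methyl-1-[(14E)-nonadec-14-en-1-yl]-7-oxabicyclo[4.1.0]hept-3-ene-2,5-dione | CCCC/C=C/CCCCCCCCCCCCCC12OC1C(=O)C(C)=C(OCC)C2=O
F7 | step 5 | (16E)-1-ethoxyhenicos-16-en-2-one | CCCC/C=C/CCCCCCCCCCCCCC(=O)COCC
F8 | step 5 | (1Z,16E)-1-ethoxyhenicosa-1,16-dien-2-yl trifluoromethanesulfonate | CCCC/C=C/CCCCCCCCCCCCC/C(OS(=O)(=O)C(F)(F)F)=C/OCC
F9 | step 9 | 1,2,4,5-tetramethoxy-3-methylbenzene | COc1cc(OC)c(OC)c(C)c1OC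
F10 | step 9 | 1,2,4,5-tetramethoxy-3-methyl-6-[(14E)-nonadec-14-en-1-yl]benzene | CCCC/C=C/CCCCCCCCCCCCCc1c(OC)c(OC)c(C)c(OC)c1OC
F11 | step 9 | 2,5-dimethoxy-3-methyl-6-[(14E)-nonadec-14-en-1-yl]cyclohexa-2,5-diene-1,4-dione | CCCC/C=C/CCCCCCCCCCCCCC1=C(OC)C(=O)C(C)=C(OC)C1=O
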